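**Strategy.** The flavone is cut at C2–C1' and C3–C4. C2 and C3 of ring C are a two-carbon bridge at the alkyne oxidation level between C1' of ring B and the C4 acyl carbon on ring A, so one acetylene unit can supply both. In a single pot, Sonogashira coupling, fluoride desilylation and acyl Sonogashira coupling join a ring B aryl iodide, ethynyltrimethylsilane and a ring A aroyl chloride into the open-chain ynone, making both bonds without closing a ring. The iodide carries the C3' oxygen as a benzyl ether; the acid chloride carries the future O1 as an ortho acetate. Amine-mediated closure of ring C and hydrogenolysis finish the synthesis.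

Key step: step 10

Assumption: the target has no stereocentres; enaminones 18 and 19 are drawn as E isomers, but their geometry is uncontrolled and irrelevant because both isomers converge on 20.

**Ring A acid chloride**

Step 1
Reactants: 1 3,4,5-trimethoxyphenol
Product: 2 6-hydroxy-2,3,4-trimethoxybenzaldehyde
Conditions: MgCl2, Et3N, (CH2O)n, MeCN, reflux; aq. HCl work-up
Reagents that add atoms: paraformaldehyde (as formaldehyde), C=O
Why: The magnesium phenoxide of 1 delivers formaldehyde to the carbon ortho to oxygen (Casnati–Skattebøl ortho-formylation, a second formaldehyde acting as hydride acceptor), and since the two ortho sites of 1 are equivalent only one aldehyde can form.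

Step 2
Reactants: 2 6-hydroxy-2,3,4-trimethoxybenzaldehyde
Product: 3 2-formyl-3,4,5-trimethoxyphenyl acetate
Conditions: Ac2O, pyridine, DMAP (cat.), CH2Cl2, 0 °C → rt
Reagents that add atoms: acetic anhydride, CC(=O)OC(C)=O
Why: DMAP-catalysed O-acylation of the hydrogen-bonded phenol is routine and turns the future O1 into the acetate that later singles it out as the ring-closing nucleophile.

Step 3
Reactants: 3 2-formyl-3,4,5-trimethoxyphenyl acetate
Product: 4 2-acetoxy-4,5,6-trimethoxybenzoic acid
Conditions: NaClO2, NaH2PO4, 2-methyl-2-butene, t-BuOH/H2O, 0 °C → rt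
Reagents that add atoms: sodium chlorite (NaClO2), [Na+].[O-]Cl=O
Why: Pinnick oxidation converts the hindered, electron-rich aldehyde into the acid under buffered conditions that spare the aryl acetate, while 2-methyl-2-butene traps the hypochlorous acid that could otherwise chlorinate the ring.

Step 4
Reactants: 4 2-acetoxy-4,5,6-trimethoxybenzoic acid
Product: 5 2-acetoxy-4,5,6-trimethoxybenzoyl chloride
Conditions: (COCl)2, DMF (cat.), CH2Cl2, 0 °C → rt; concentrate, use crude
Reagents that add atoms: oxalyl chloride, O=C(Cl)C(=O)Cl
Why: Chlorination of the acid by oxalyl chloride with catalytic DMF (Vilsmeier-type activation) proceeds at or below room temperature, as for O-acetylsalicyloyl chloride, and the volatile by-products allow the crude chloride to be used directly.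

**Ring B iodide**

Step 5
Reactants: 6 2,6-dimethoxyphenol (syringol)
Product: 7 2-(benzyloxy)-1,3-dimethoxybenzene
Conditions: BnBr, K2CO3, DMF, 60 °C
Reagents that add atoms: benzyl bromide, BrCc1ccccc1
Why: Williamson etherification of the phenoxide is dependable even for this doubly flanked phenol and installs a group that should survive organolithium, copper, palladium, fluoride and amine and be removed by hydrogenolysis at the end.

Step 6
Reactants: 7 2-(benzyloxy)-1,3-dimethoxybenzene
Product: 8 3-(benzyloxy)-1,5-dibromo-2,4-dimethoxybenzene
Conditions: NBS (2.1 equiv), MeCN, 0 °C → rt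
Reagents that add atoms: N-bromosuccinimide, O=C1CCC(=O)N1Br
Why: Electrophilic aromatic bromination should occur twice, each time para to one outer methoxy group and ortho to the other, while the remaining position is meta to both and stays free, giving the symmetrical dibromide.

Step 7
Reactants: 8 3-(benzyloxy)-1,5-dibromo-2,4-dimethoxybenzene
Product: 11 3-(benzyloxy)-5-bromo-2,4-dimethoxyphenol, via aryllithium 9 (not isolated), via dimethyl arylboronate 10 (not isolated)
Conditions: n-BuLi (1.0 equiv), THF, −78 °C; B(OMe)3, −78 °C → rt; AcOH, 30% aq. H2O2, 0 °C → rt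
Reagents that add atoms: hydrogen peroxide, OO
Why: Bromine–lithium exchange with one equivalent of n-BuLi differentiates the two equivalent bromines because the first exchange makes the ring too electron-rich for a second, and borylation followed by peroxide oxidation (1,2-aryl shift from boron to oxygen) converts the C–Li bond into the C–O bond.

Step 8
Reactants: 11 3-(benzyloxy)-5-bromo-2,4-dimethoxyphenol
Product: 12 3-(benzyloxy)-1-bromo-2,4,5-trimethoxybenzene
Conditions: MeI, K2CO3, acetone, reflux
Reagents that add atoms: iodomethane, CI
Why: Williamson O-methylation of the unhindered phenol completes the 2,4,5-trimethoxy pattern and leaves the benzyl ether as the only differentiated oxygen.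

Step 9
Reactants: 12 3-(benzyloxy)-1-bromo-2,4,5-trimethoxybenzene
Product: 13 3-(benzyloxy)-1-iodo-2,4,5-trimethoxybenzene
Conditions: CuI (5 mol%), trans-N,N'-dimethylcyclohexane-1,2-diamine (10 mol%), NaI (2 equiv), 1,4-dioxane, 110 °C
Reagents that add atoms: sodium iodide (NaI), [Na+].[I-]
Why: Copper-catalysed halogen exchange (aromatic Finkelstein reaction) is driven toward the iodide by precipitation of NaBr from dioxane and supplies a halide reactive enough for mild Sonogashira coupling on this electron-rich ring.

**Assembly and endgame**

Step 10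
Reactants: 13 3-(benzyloxy)-1-iodo-2,4,5-trimethoxybenzene; 14 ethynyltrimethylsilane; 5 2-acetoxy-4,5,6-trimethoxybenzoyl chloride
Product: 17 2-{3-[3-(benzyloxy)-2,4,5-trimethoxyphenyl]prop-2-ynoyl}-3,4,5-trimethoxyphenyl acetate, via silylalkyne 15 (not isolated), via terminal alkyne 16 (not isolated)
Conditions: 13, 14 (1.05 equiv), PdCl2(PPh3)2 (2 mol%), CuI (4 mol%), Et3N, THF, rt → 40 °C; TBAF (1.0 equiv, THF, dried over 4 Å sieves), rt; then 5 (1.2 equiv), Et3N, rt → 40 °C
Reagents that add atoms: none
Why: Zerovalent palladium, formed in the flask from PdCl2(PPh3)2, inserts into the C–I bond of 13, the copper acetylide of 14 transmetalates and reductive elimination forges C2–C1' to give 15 (Sonogashira coupling). One equivalent of dry fluoride then cleaves the C–Si bond, the proton coming from the triethylammonium iodide already present, so 16 is released and the fluoride is spent as Me3SiF before any acyl chloride or aryl acetate enters the flask. The same palladium and copper species then take 5 through oxidative addition at the C–Cl bond, transmetalation and reductive elimination to forge C3–C4; the closest known reaction types are the acyl Sonogashira coupling and one-pot coupling–desilylation–coupling sequences of aryl iodides, silylacetylenes and acid chlorides. No ring is closed and no stereocentre is created. The step needs the two couplings to occur in the right order and the acid chloride to react in preference to the aryl acetate: silicon blocks the second alkyne terminus until the aryl coupling is finished, the acid chloride is far more reactive toward palladium than the ester, and the acetate on the future O1 (not the C5 methoxy oxygen) is carried through as the latent nucleophile for ring C.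

Step 11
Reactants: 17 2-{3-[3-(benzyloxy)-2,4,5-trimethoxyphenyl]prop-2-ynoyl}-3,4,5-trimethoxyphenyl acetate
Product: 20 2-[3-(benzyloxy)-2,4,5-trimethoxyphenyl]-5,6,7-trimethoxy-4H-chromen-4-one, via acetoxy enaminone 18 (not isolated), via hydroxy enaminone 19 (not isolated)
Conditions: Et2NH (10 equiv), EtOH, rt → 60 °C
Reagents that add atoms: none
Why: Conjugate addition of diethylamine to the ynone gives a β-amino enone that cannot close 5-exo, aminolysis of the aryl acetate frees the phenol, and 6-endo addition–elimination at C2 with loss of diethylamine gives the chromone (the known amine-mediated flavone closure of ortho-acyloxyaryl ynones).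

Step 12
Reactants: 20 2-[3-(benzyloxy)-2,4,5-trimethoxyphenyl]-5,6,7-trimethoxy-4H-chromen-4-one
Product: 21 Agecorynin G, 2-(3-hydroxy-2,4,5-trimethoxyphenyl)-5,6,7-trimethoxy-4H-chromen-4-one
Conditions: H2 (1 atm), 10% Pd/C, EtOAc/MeOH, rt
Reagents that add atoms: none
Why: Hydrogenolysis of the benzyl aryl ether over Pd/C at atmospheric pressure should be faster than reduction of the chromone C2–C3 double bond and leaves the six methyl ethers untouched.

**Compound list**

1 | 3,4,5-trimethoxyphenol | COc1cc(O)cc(OC)c1OC | starting material
2 | 6-hydroxy-2,3,4-trimethoxybenzaldehyde | COc1cc(O)c(C=O)c(OC)c1OC | intermediate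
3 | 2-formyl-3,4,5-trimethoxyphenyl acetate | COc1cc(OC(C)=O)c(C=O)c(OC)c1OC | intermediate
4 | 2-acetoxy-4,5,6-trimethoxybenzoic acid | COc1cc(OC(C)=O)c(C(=O)O)c(OC)c1OC | intermediate
5 | 2-acetoxy-4,5,6-trimethoxybenzoyl chloride | COc1cc(OC(C)=O)c(C(=O)Cl)c(OC)c1OC | intermediate
6 | 2,6-dimethoxyphenol (syringol) | COc1cccc(OC)c1O | starting material
7 | 2-(benzyloxy)-1,3-dimethoxybenzene | COc1cccc(OC)c1OCc1ccccc1 | intermediate
8 | 3-(benzyloxy)-1,5-dibromo-2,4-dimethoxybenzene | COc1c(Br)cc(Br)c(OC)c1OCc1ccccc1 | intermediate
9 | [3-(benzyloxy)-5-bromo-2,4-dimethoxyphenyl]lithium | [Li]c1cc(Br)c(OC)c(OCc2ccccc2)c1OC | intermediate (not isolated)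
10 | dimethyl [3-(benzyloxy)-5-bromo-2,4-dimethoxyphenyl]boronate | COB(OC)c1cc(Br)c(OC)c(OCc2ccccc2)c1OC | intermediate (not isolated)
11 | 3-(benzyloxy)-5-bromo-2,4-dimethoxyphenol | COc1c(O)cc(Br)c(OC)c1OCc1ccccc1 | intermediate
12 | 3-(benzyloxy)-1-bromo-2,4,5-trimethoxybenzene | COc1cc(Br)c(OC)c(OCc2ccccc2)c1OC | intermediate
13 | 3-(benzyloxy)-1-iodo-2,4,5-trimethoxybenzene | COc1cc(I)c(OC)c(OCc2ccccc2)c1OC | intermediate
14 | ethynyltrimethylsilane | C#C[Si](C)(C)C | starting material
15 | {[3-(benzyloxy)-2,4,5-trimethoxyphenyl]ethynyl}trimethylsilane | COc1cc(C#C[Si](C)(C)C)c(OC)c(OCc2ccccc2)c1OC | intermediate (not isolated)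
16 | 3-(benzyloxy)-1-ethynyl-2,4,5-trimethoxybenzene | COc1cc(C#C)c(OC)c(OCc2ccccc2)c1OC | intermediate (not isolated)
17 | 2-{3-[3-(benzyloxy)-2,4,5-trimethoxyphenyl]prop-2-ynoyl}-3,4,5-trimethoxyphenyl acetate | COc1cc(OC(C)=O)c(C(=O)C#Cc2cc(OC)c(OC)c(OCc3ccccc3)c2OC)c(OC)c1OC | intermediate
18 | 2-{(2E)-3-[3-(benzyloxy)-2,4,5-trimethoxyphenyl]-3-(diethylamino)prop-2-enoyl}-3,4,5-trimethoxyphenyl acetate | CCN(CC)/C(=C/C(=O)c1c(OC(C)=O)cc(OC)c(OC)c1OC)c1cc(OC)c(OC)c(OCc2ccccc2)c1OC | intermediate (not isolated)
19 | (2E)-3-[3-(benzyloxy)-2,4,5-trimethoxyphenyl]-3-(diethylamino)-1-(2-hydroxy-4,5,6-trimethoxyphenyl)prop-2-en-1-one | CCN(CC)/C(=C/C(=O)c1c(O)cc(OC)c(OC)c1OC)c1cc(OC)c(OC)c(OCc2ccccc2)c1OC | intermediate (not isolated)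
20 | 2-[3-(benzyloxy)-2,4,5-trimethoxyphenyl]-5,6,7-trimethoxy-4H-chromen-4-one | COc1cc(-c2cc(=O)c3c(OC)c(OC)c(OC)cc3o2)c(OC)c(OCc4ccccc4)c1OC | intermediate
21 | Agecorynin G, 2-(3-hydroxy-2,4,5-trimethoxyphenyl)-5,6,7-trimethoxy-4H-chromen-4-one | COc1cc(-c2cc(=O)c3c(OC)c(OC)c(OC)cc3o2)c(OC)c(O)c1OC | target

**Step count**

Total: 12 steps. Longest linear sequence: 8 steps (steps 5 to 12, from syringol 6 to 21).

**Steps most likely to fail**

Step 10. Residual water or fluoride may consume the acid chloride, the free alkyne may dimerise oxidatively on copper, and oxidative addition or transmetalation at the doubly ortho-substituted aroyl chloride may be slow, so that the second coupling stalls. The fallback sets out from 13 and 1 and comes back at 20. Iodide 13 would be coupled with 14 as before and the silyl group removed with K2CO3 in MeOH, so that 16 is isolated. Separately, 1 would be iodinated ortho to the hydroxyl with NIS in MeCN to give 2-iodo-3,4,5-trimethoxyphenol F1, which would be acetylated (Ac2O, pyridine) to 2-iodo-3,4,5-trimethoxyphenyl acetate F2. A palladium-catalysed carbonylative Sonogashira annulation of F2 with 16 under CO (1 atm) in Et2NH (PdCl2(PPh3)2, dppp, 40–60 °C) would then build the acyl carbon from carbon monoxide instead of an acid chloride. Through the same amine-mediated deacetylation and 6-endo closure it should deliver 20 directly.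

Step 7. A second exchange or proton transfer between the aryllithium and unreacted dibromide may scramble the bromine count, and the electron-rich phenol may be over-oxidised toward a quinone in the peroxide stage. The fallback sets out from 7, comes back at 11 and uses no organolithium. Vilsmeier–Haack formylation of 7 (POCl3, DMF) para to one methoxy group would give 3-(benzyloxy)-2,4-dimethoxybenzaldehyde F3. NBS bromination, directed to C5 by both methoxy groups and by the meta-directing formyl group, would give 3-(benzyloxy)-5-bromo-2,4-dimethoxybenzaldehyde F4. Baeyer–Villiger (Dakin-type) oxidation with mCPBA would give 3-(benzyloxy)-5-bromo-2,4-dimethoxyphenyl formate F5, and methanolysis (K2CO3, MeOH) would return 11.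

Step 11. Deacetylation may run ahead of amine addition, so that the free phenoxide attacks the alkyne carbon next to the carbonyl in a 5-exo (aurone-type) closure, or aminolysis of the hindered acetate may stall at the acetoxy enaminone. The fallback sets out from 17, comes back at 20 and uses acid in place of amine. HCl in MeOH (generated from AcCl) would transesterify the aryl acetate to give 3-[3-(benzyloxy)-2,4,5-trimethoxyphenyl]-1-(2-hydroxy-4,5,6-trimethoxyphenyl)prop-2-yn-1-one F6. Catalytic TfOH in CH2Cl2 would then close ring C by 6-endo-dig oxa-Michael addition to the protonated ynone, in which C2 is the only activated electrophilic site. Partial loss of the benzyl group under acid would be harmless, since it is removed in the next step.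

**Further compounds**

F1 | step 10 | 2-iodo-3,4,5-trimethoxyphenol | COc1cc(O)c(I)c(OC)c1OC
F2 | step 10 | 2-iodo-3,4,5-trimethoxyphenyl acetate | COc1cc(OC(C)=O)c(I)c(OC)c1OC
F3 | step 7 | 3-(benzyloxy)-2,4-dimethoxybenzaldehyde | COc1ccc(C=O)c(OC)c1OCc1ccccc1
F4 | step 7 | 3-(benzyloxy)-5-bromo-2,4-dimethoxybenzaldehyde | COc1c(Br)cc(C=O)c(OC)c1OCc1ccccc1
F5 | step 7 | 3-(benzyloxy)-5-bromo-2,4-dimethoxyphenyl formate | COc1c(Br)cc(OC=O)c(OC)c1OCc1ccccc1
F6 | step 11 | 3-[3-(benzyloxy)-2,4,5-trimethoxyphenyl]-1-(2-hydroxy-4,5,6-trimethoxyphenyl)prop-2-yn-1-one | COc1cc(O)c(C(=O)C#Cc2cc(OC)c(OC)c(OCc3ccccc3)c2OC)c(OC)c1OC
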